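**Total synthesis proposal for the target, 4-hydroxy-2-(4-hydroxy-2-methoxyphenyl)-6-methoxy-5-(3-methylbut-2-en-1-yl)-1-benzofuran-3-carbaldehyde (compound 20)**

## Analysis of the target

The target is a 2-aryl-1-benzofuran (O1, C2, C3, C3a, C4 to C7, C7a; aryl carbons C1' to C6'). The furan ring carries a formyl group at C3 and a 4-hydroxy-2-methoxyphenyl ring at C2. The benzo ring carries OH at C4, a 3-methylbut-2-enyl (prenyl) chain at C5, OMe at C6 and hydrogen only at C7. There is no stereocentre, and the prenyl alkene ends in two identical methyl groups, so no configuration has to be set or guarded. The sensitive groups are the prenyl alkene next to a free phenol (acid can close it to a dimethylchroman; hydrogenolysis and electrophilic oxidants are excluded), the electron-rich heteroaryl aldehyde, and two phenols that must be told apart from two methyl ethers. The difficulty is the benzo ring: five of its six positions are substituted, and the prenyl group sits between two oxygens that differ (OH and OMe). Late prenylation or formylation of a finished 4,6-dioxygenated benzofuran would have to choose between C5 and C7, or between C3 and C7. The strategy rests on the fact that C7a, C6 and C4 bear oxygen and alternate with C7, C5 and C3a. This is the phloroglucinol pattern, the aromatised form of a chain with a carbonyl at every second carbon, so C5 can be the α-carbon of a ketone that already carries the prenyl chain and C6 can come from an ester carbonyl.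

## Retrosynthetic reasoning

**20 back to 19.** The last bond cut is the O4'–CH2 bond of an acetal protecting group. This group survives enolates, hydroxide, alkoxide, organozinc, palladium and hydride. Its acid removal is placed at the aldehyde stage, where the 3-substituent no longer ionises and the 4-hydroxyl is tied to the formyl oxygen.

**19 back to 17 through 18.** The formyl group is traced back through carbinol 18 to the tert-butyl ester 17. No skeletal bond is cut here: the C3 carbon is meant to be in place from the first carbon–carbon bond formation, so no formylation has to choose between C3 and C7. The ester is tert-butyl because, earlier on, it stands beside an enolisable acyl chain and must not serve as an acyl acceptor.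

**17 back to 16.** The O6–CH3 bond is cut. The forward step must methylate the 6-hydroxyl of diol 16 and leave the 4-hydroxyl, which is wedged between the prenyl chain and the C3 ester and hydrogen-bonded to it.

**16 back to 14 (key disconnection).** The C5–C6 bond is cut, which opens the whole benzo ring to furan keto ester 14. C6 becomes the carbonyl carbon of a furylacetate ester and C5 the α-carbon of a furyl ketone whose chain already carries the prenyl unit. Cutting C4–C5 instead would make the acceptor a ring-bound ester that is conjugated with the furan oxygen and crowded by the tert-butyl ester. Cutting the C5–prenyl bond would bring back the C5/C7 and O/C alkylation problem. The gain is one ring, all three ring oxygens and the prenyl position in a single step. The forward reaction needs the ketone enolate to find the acetate ester even though the acetate CH2 is the more acidic site, and it must close the six-membered ring, not attack the C3 ester.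

**14 back to 11 and 12.** The bond between the ketone carbonyl and its chain CH2 is cut. The acyl donor is thioester 11 and the chain arrives as the alkylzinc reagent 13, made from bromide 12. A thioester is preferred to an acid chloride because an acid chloride beside a tert-butyl ester tends to collapse to a cyclic anhydride with loss of the tert-butyl group, and chloride acidity endangers the acetal. The organozinc partner touches neither the esters nor the product ketone.

**11 back to 7 through 10, 9 and 8.** Thioester 11 comes from acid 10, whose ring carboxyl must be distinguished from the acetate carboxyl. Direct partial hydrolysis of triester 7 would free the wrong (aliphatic) acid. Both methyl esters are therefore hydrolysed to diacid 8, which is closed to the cyclic anhydride 9 and reopened with an alcohol at the more electrophilic aliphatic carbonyl. That puts the methyl ester on the side chain and the free acid on the ring.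

**7 back to 4 and 5.** The furan ring is cut at O1–C5 and C3–C4 (furan numbering), giving the 1,4-diketone 6. This in turn is cut at its central bond into the α-bromo β-keto ester 4 and the enolate of diester 5. Compound 5 supplies the ring carboxyl and the acetate arm in one piece and, having a single ketone, leaves no choice in the ring closure. Compound 4 supplies the aryl ring and the C3 carbon.

**4 back to 1 through 3 and 2.** Bromide 4 comes from β-keto ester 3, which is cut between the aroyl carbon and the CH2 (a crossed Claisen condensation on benzoate 2). Benzoate 2 is the protected form of commercial phenol 1, so the 2'-methoxy group and the 4'-oxygen are bought in place.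

## Alternatives that were turned down

**Alternative 1: the 2-aryl ring grown by cycloaddition.** The disconnection removes the aryl ring itself (C1'–C2' and C5'–C6'), leading back to the 2-ethynylbenzofuran-3-carbaldehyde A2 and the electron-rich diene A3. In the forward step the unsubstituted diene terminus would bond to the terminal alkyne carbon and the ketene-acetal carbon to the internal one. Loss of one methoxy group and of the silyl group would aromatise the adduct to A1, which is one ester cleavage from the target.
- For it: the polarity of A3 fixes the 2'-OMe/4'-OH pattern, and the formyl group and free 4'-hydroxyl are already present. On endgame length it is stronger than the chosen route.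
- Against it: the alkyne of A2 is activated only vinylogously by the formyl group through C2=C3 and is counter-polarised by three oxygen donors. The formyl group itself is a competent partner for a diene like A3. Most important, A2 already contains the complete prenylated, differentially oxygenated benzo ring, so the real problem is left unsolved and the key step builds the ring that can be bought with compound 1.
- Comparison: the chosen strategy uses its key step on the difficult ring and takes the easy one from the shelf.

**Alternative 2: tethered C2 arylation through a coumestan.** The disconnection is C2–C1', with the two halves joined as the aryl ester A5 between the C3 carboxyl and the future 2'-oxygen. Zerovalent palladium would insert into the aryl–bromine bond, metalate the furan C2–H with carbonate assistance, and reductive elimination would close the lactone ring of coumestan A4.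
- For it: the ring closure has no regiochemical question and belongs to a robust reaction class. On the reliability of the key bond formation it is at least the equal of the Claisen closure.
- Against it: an aryl ester must survive hot carbonate. After A4 the lactone must be opened reductively, the freed 2'-phenol methylated, the carbinol re-oxidised and two acetals removed, which is as many operations as the chosen route needs after its key step. The acid half of A5 again carries the finished benzo ring, whose synthesis would come on top.
- Comparison: the chosen strategy builds that ring and has the 2'-methoxy group from the start.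

**Alternative 3: benzannulation of a furyl diazoketone.** Four bonds of the benzo ring are cut (C7–C7a, C6–C7, C4–C5, C3a–C4), leading back to diazoketone A7 and methoxyalkyne A8. Irradiation would give a furylketene by Wolff shift. This would add to A8 to give a cyclobutenone, which opens to a dienylketene and closes by a six-electron process onto the free β-carbon of the furan, giving phenol A6.
- For it: four bonds form in one step. The alkyne places the prenyl group at C5 and delivers O6 already methylated and O4 free, so no selective methylation is needed. On this point, and in convergence, it is stronger than the chosen strategy.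
- Against it: A7 is a diazo compound, and A8 is an alkynyl ether with a doubly activated CH2 that is prone to isomerisation and hydration. The ketene can be intercepted by the prenyl alkene or can dimerise, and photolysis limits throughput. A7 itself needs a differentiated 2-arylfuran dicarboxylate, so it is not cheaper to make than 14. Three operations still follow A6.
- Comparison: the chosen strategy offers ionic, thermodynamically driven steps with bench-stable intermediates, at the price of one selective methylation.

Key step: step 9

Remark on the chemistry: 1, 5 and 12 are taken as bought; the stereogenic carbons of 4, 6 and 15 are labile and racemic, and none survives into the target.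

## Route

Step 1
Reactants: 1 methyl 4-hydroxy-2-methoxybenzoate
Product: 2 methyl 2-methoxy-4-(methoxymethoxy)benzoate
Conditions: MOMCl (1.5 equiv), i-Pr2NEt (2 equiv), CH2Cl2, 0 °C → rt
Reagents that add atoms: chloromethyl methyl ether, COCCl
Why: O-alkylation of the phenol to a methoxymethyl acetal; the ester and the aryl methyl ether are inert, and the acetal withstands every basic, organometallic and hydride step that follows.

Step 2
Reactants: 2 methyl 2-methoxy-4-(methoxymethoxy)benzoate
Product: 3 tert-butyl 3-[2-methoxy-4-(methoxymethoxy)phenyl]-3-oxopropanoate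
Conditions: t-BuOAc (2.5 equiv), LiN(i-Pr)2 (2.5 equiv), THF, −78 °C; 2, −78 → −20 °C; then AcOH
Reagents that add atoms: tert-butyl acetate, CC(=O)OC(C)(C)C
Why: Crossed Claisen condensation of the lithium enolate of tert-butyl acetate with the non-enolisable benzoate; the product is taken out of the equilibrium as its stabilised enolate, which consumes the second equivalent of base and prevents double addition.

Step 3
Reactants: 3 tert-butyl 3-[2-methoxy-4-(methoxymethoxy)phenyl]-3-oxopropanoate
Product: 4 tert-butyl 2-bromo-3-[2-methoxy-4-(methoxymethoxy)phenyl]-3-oxopropanoate (racemic)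
Conditions: NBS (1.0 equiv), NH4OAc (10 mol %), Et2O, 0 °C → rt
Reagents that add atoms: N-bromosuccinimide, O=C1CCC(=O)N1Br
Why: Electrophilic α-bromination of the β-keto ester enol; the enol is far more nucleophilic than the acyl-deactivated arene, and one equivalent should stop at the monobromide.

Step 4
Reactants: 4 tert-butyl 2-bromo-3-[2-methoxy-4-(methoxymethoxy)phenyl]-3-oxopropanoate; 5 dimethyl 3-oxopentanedioate
Product: 7 3-tert-butyl 4-methyl 5-(2-methoxy-2-oxoethyl)-2-[2-methoxy-4-(methoxymethoxy)phenyl]furan-3,4-dicarboxylate, via tetracarbonyl 1,4-diketone 6 (not isolated)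
Conditions: 5 (1.2 equiv), NaH (1.2 equiv), THF, 0 °C; 4, 0 °C → rt; crude 6: CSA (10 mol %), 4 Å MS, CH2Cl2, rt → 40 °C
Reagents that add atoms: none
Why: Alkylation of the sodium enolate of 5 by the doubly activated bromide gives the 1,4-diketone 6 (classical tetra-acylethane synthesis); the more acidic partner is the nucleophile, so that bromine transfer to it is uphill. Paal–Knorr cyclodehydration then closes the furan: the enol oxygen of the aroyl unit adds to the only ketone of the other half, and water is lost readily because the hydroxyl lies β to an ester. A weak anhydrous acid is chosen to spare the tert-butyl ester and the acetal.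

Step 5
Reactants: 7 3-tert-butyl 4-methyl 5-(2-methoxy-2-oxoethyl)-2-[2-methoxy-4-(methoxymethoxy)phenyl]furan-3,4-dicarboxylate
Product: 8 4-(tert-butoxycarbonyl)-2-(carboxymethyl)-5-[2-methoxy-4-(methoxymethoxy)phenyl]furan-3-carboxylic acid
Conditions: LiOH·H2O (5 equiv), THF–MeOH–H2O, rt → 40 °C; 1 M HCl to pH 3, 0 °C
Reagents that add atoms: lithium hydroxide, [Li+].[OH-]
Why: Saponification of both methyl esters by acyl–oxygen cleavage; the tert-butyl ester resists hydroxide for steric reasons, and brief cold acidification leaves it and the acetal intact.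

Step 6
Reactants: 8 4-(tert-butoxycarbonyl)-2-(carboxymethyl)-5-[2-methoxy-4-(methoxymethoxy)phenyl]furan-3-carboxylic acid
Product: 10 4-(tert-butoxycarbonyl)-2-(2-methoxy-2-oxoethyl)-5-[2-methoxy-4-(methoxymethoxy)phenyl]furan-3-carboxylic acid, via cyclic anhydride 9 (not isolated)
Conditions: DCC (1.05 equiv), CH2Cl2, 0 °C → rt; filter; MeOH, 50 °C
Reagents that add atoms: methanol, CO
Why: Carbodiimide dehydration gives the six-membered anhydride of the homophthalic type. Methanol opens it at the CH2-bound carbonyl, which is not conjugated and not crowded, and not at the furoyl carbonyl, which is deactivated by the furan oxygen and shielded by the tert-butyl ester; this is the known regiochemistry of homophthalic anhydride alcoholysis.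

Step 7
Reactants: 10 4-(tert-butoxycarbonyl)-2-(2-methoxy-2-oxoethyl)-5-[2-methoxy-4-(methoxymethoxy)phenyl]furan-3-carboxylic acid
Product: 11 tert-butyl 4-[(ethylsulfanyl)carbonyl]-5-(2-methoxy-2-oxoethyl)-2-[2-methoxy-4-(methoxymethoxy)phenyl]furan-3-carboxylate
Conditions: EtSH (2 equiv), EDC·HCl (1.3 equiv), DMAP (10 mol %), CH2Cl2, 0 °C → rt
Reagents that add atoms: ethanethiol, CCS
Why: Steglich-type thioesterification under near-neutral conditions; the thioester is a storable acyl donor and avoids an acid chloride beside the tert-butyl ester and the acetal.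

Step 8
Reactants: 11 tert-butyl 4-[(ethylsulfanyl)carbonyl]-5-(2-methoxy-2-oxoethyl)-2-[2-methoxy-4-(methoxymethoxy)phenyl]furan-3-carboxylate; 12 5-bromo-2-methylpent-2-ene
Product: 14 tert-butyl 5-(2-methoxy-2-oxoethyl)-2-[2-methoxy-4-(methoxymethoxy)phenyl]-4-(5-methylhex-4-enoyl)furan-3-carboxylate, via bromo(4-methylpent-3-en-1-yl)zinc 13 (not isolated)
Conditions: 12 (2.5 equiv), Zn dust, LiCl, THF, 50 °C; then 11, PdCl2(PPh3)2 (5 mol %), THF–toluene, rt
Reagents that add atoms: none
Why: Fukuyama coupling: zinc inserts into the primary bromide, zerovalent palladium inserts into the acyl–sulfur bond, and transmetalation followed by reductive elimination gives the ketone. Alkylzinc halides add neither to the esters nor to the product ketone.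

Step 9
Reactants: 14 tert-butyl 5-(2-methoxy-2-oxoethyl)-2-[2-methoxy-4-(methoxymethoxy)phenyl]-4-(5-methylhex-4-enoyl)furan-3-carboxylate
Product: 16 tert-butyl 4,6-dihydroxy-2-[2-methoxy-4-(methoxymethoxy)phenyl]-5-(3-methylbut-2-en-1-yl)-1-benzofuran-3-carboxylate, via cyclic 1,3-diketone 15 (not isolated)
Conditions: NaOMe (4 equiv), MeOH (degassed, Ar), 65 °C; 1 M HCl to pH 5, 0 °C
Reagents that add atoms: none
Why: Methoxide deprotonates 14 reversibly; the furylacetate CH2 is the most acidic site, but its enolate has no acceptor within reach (attack on the ketone would be a four-membered closure), so it is only a resting state. The minor ketone enolate, formed at the CH2 that carries the prenyl unit, adds to the acetate ester carbonyl in a 6-exo-trig closure and methoxide leaves, forming C5–C6 and the cyclic 1,3-diketone 15. Diketone 15 enolises at once to the aromatic 4,6-diol, which is held as its phenoxide, and this makes the sequence irreversible. The closest known reaction type is the alkoxide-mediated intramolecular Claisen (Dieckmann-type) cyclisation of (2-acylaryl)acetic esters to 1,3-dihydroxyarenes, the laboratory counterpart of polyketide folding. The selectivity needed is six-membered closure onto the acetate ester over five-membered closure onto the C3 ester; the bulk of the tert-butyl group, the strain of a five-membered ring fused across the furan 3,4-bond and the absence of an aromatic product on that path secure it. An equilibrating alkoxide is used on purpose, because a stoichiometric amide base would turn the acetate into its enolate and switch the acceptor off; methoxide matches the methyl ester, so ester exchange changes nothing. The prenyl position is fixed by the constitution of the chain, and the only new stereocentre, C5 of 15, is lost on enolisation.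

Step 10
Reactants: 16 tert-butyl 4,6-dihydroxy-2-[2-methoxy-4-(methoxymethoxy)phenyl]-5-(3-methylbut-2-en-1-yl)-1-benzofuran-3-carboxylate
Product: 17 tert-butyl 4-hydroxy-6-methoxy-2-[2-methoxy-4-(methoxymethoxy)phenyl]-5-(3-methylbut-2-en-1-yl)-1-benzofuran-3-carboxylate
Conditions: MeI (1.1 equiv), K2CO3 (1.2 equiv), acetone, rt
Reagents that add atoms: iodomethane, CI
Why: Williamson methylation with one equivalent; the 6-hydroxyl has only H7 and the prenyl chain as neighbours, whereas the 4-hydroxyl is wedged between the prenyl chain and the tert-butyl ester and hydrogen-bonded to its carbonyl oxygen, so the 6-phenoxide should react first.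

Step 11
Reactants: 17 tert-butyl 4-hydroxy-6-methoxy-2-[2-methoxy-4-(methoxymethoxy)phenyl]-5-(3-methylbut-2-en-1-yl)-1-benzofuran-3-carboxylate
Product: 18 3-(hydroxymethyl)-6-methoxy-2-[2-methoxy-4-(methoxymethoxy)phenyl]-5-(3-methylbut-2-en-1-yl)-1-benzofuran-4-ol
Conditions: LiAlH4 (3 equiv), THF, 0 °C → rt; aq. potassium sodium tartrate
Reagents that add atoms: none
Why: Hydride reduction of the ester to the primary alcohol after deprotonation of the phenol; the isolated alkene, the aryl ethers and the acetal are inert, and the non-acidic work-up protects the easily ionised furylmethanol, which is used at once.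

Step 12
Reactants: 18 3-(hydroxymethyl)-6-methoxy-2-[2-methoxy-4-(methoxymethoxy)phenyl]-5-(3-methylbut-2-en-1-yl)-1-benzofuran-4-ol
Product: 19 4-hydroxy-6-methoxy-2-[2-methoxy-4-(methoxymethoxy)phenyl]-5-(3-methylbut-2-en-1-yl)-1-benzofuran-3-carbaldehyde
Conditions: MnO2 (activated, 15 equiv), CH2Cl2, rt
Reagents that add atoms: none
Why: Surface oxidation of a heteroaryl (benzylic-type) carbinol by MnO2, which stops at the aldehyde under neutral conditions and leaves the trisubstituted alkene and the hindered phenol alone.

Step 13
Reactants: 19 4-hydroxy-6-methoxy-2-[2-methoxy-4-(methoxymethoxy)phenyl]-5-(3-methylbut-2-en-1-yl)-1-benzofuran-3-carbaldehyde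
Product: 20 4-hydroxy-2-(4-hydroxy-2-methoxyphenyl)-6-methoxy-5-(3-methylbut-2-en-1-yl)-1-benzofuran-3-carbaldehyde
Conditions: 2 M HCl (aq.), MeOH–THF, 40 °C
Reagents that add atoms: none
Why: Acid-catalysed acetal hydrolysis through an oxocarbenium ion; at the aldehyde stage the 3-substituent no longer ionises, and the 4-hydroxyl is tied to the formyl oxygen, which lowers its tendency to add to the prenyl double bond.

## Compound list

1 | methyl 4-hydroxy-2-methoxybenzoate | COC(=O)c1ccc(O)cc1OC | starting material
2 | methyl 2-methoxy-4-(methoxymethoxy)benzoate | COCOc1ccc(C(=O)OC)c(OC)c1 | intermediate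
3 | tert-butyl 3-[2-methoxy-4-(methoxymethoxy)phenyl]-3-oxopropanoate | COCOc1ccc(C(=O)CC(=O)OC(C)(C)C)c(OC)c1 | intermediate
4 | tert-butyl 2-bromo-3-[2-methoxy-4-(methoxymethoxy)phenyl]-3-oxopropanoate (racemic) | COCOc1ccc(C(=O)C(Br)C(=O)OC(C)(C)C)c(OC)c1 | intermediate
5 | dimethyl 3-oxopentanedioate | COC(=O)CC(=O)CC(=O)OC | starting material
6 | 1-tert-butyl 2,4-dimethyl 1-[2-methoxy-4-(methoxymethoxy)benzoyl]-3-oxobutane-1,2,4-tricarboxylate (mixture of diastereomers and enol forms, not isolated) | COC(=O)CC(=O)C(C(=O)OC)C(C(=O)OC(C)(C)C)C(=O)c1ccc(OCOC)cc1OC | intermediate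
7 | 3-tert-butyl 4-methyl 5-(2-methoxy-2-oxoethyl)-2-[2-methoxy-4-(methoxymethoxy)phenyl]furan-3,4-dicarboxylate | COC(=O)Cc1oc(-c2ccc(OCOC)cc2OC)c(C(=O)OC(C)(C)C)c1C(=O)OC | intermediate
8 | 4-(tert-butoxycarbonyl)-2-(carboxymethyl)-5-[2-methoxy-4-(methoxymethoxy)phenyl]furan-3-carboxylic acid | OC(=O)Cc1oc(-c2ccc(OCOC)cc2OC)c(C(=O)OC(C)(C)C)c1C(=O)O | intermediate
9 | tert-butyl 2-[2-methoxy-4-(methoxymethoxy)phenyl]-4,6-dioxo-6,7-dihydro-4H-furo[3,2-c]pyran-3-carboxylate (not isolated) | COCOc1ccc(-c2oc3c(c2C(=O)OC(C)(C)C)C(=O)OC(=O)C3)c(OC)c1 | intermediate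
10 | 4-(tert-butoxycarbonyl)-2-(2-methoxy-2-oxoethyl)-5-[2-methoxy-4-(methoxymethoxy)phenyl]furan-3-carboxylic acid | COC(=O)Cc1oc(-c2ccc(OCOC)cc2OC)c(C(=O)OC(C)(C)C)c1C(=O)O | intermediate
11 | tert-butyl 4-[(ethylsulfanyl)carbonyl]-5-(2-methoxy-2-oxoethyl)-2-[2-methoxy-4-(methoxymethoxy)phenyl]furan-3-carboxylate | CCSC(=O)c1c(CC(=O)OC)oc(-c2ccc(OCOC)cc2OC)c1C(=O)OC(C)(C)C | intermediate
12 | 5-bromo-2-methylpent-2-ene | CC(C)=CCCBr | starting material
13 | bromo(4-methylpent-3-en-1-yl)zinc (not isolated) | CC(C)=CCC[Zn]Br | intermediate
14 | tert-butyl 5-(2-methoxy-2-oxoethyl)-2-[2-methoxy-4-(methoxymethoxy)phenyl]-4-(5-methylhex-4-enoyl)furan-3-carboxylate | COC(=O)Cc1oc(-c2ccc(OCOC)cc2OC)c(C(=O)OC(C)(C)C)c1C(=O)CCC=C(C)C | intermediate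
15 | tert-butyl 2-[2-methoxy-4-(methoxymethoxy)phenyl]-5-(3-methylbut-2-en-1-yl)-4,6-dioxo-4,5,6,7-tetrahydro-1-benzofuran-3-carboxylate (racemic, not isolated) | COc1cc(OCOC)ccc1-c1oc2c(c1C(=O)OC(C)(C)C)C(=O)C(CC=C(C)C)C(=O)C2 | intermediate
16 | tert-butyl 4,6-dihydroxy-2-[2-methoxy-4-(methoxymethoxy)phenyl]-5-(3-methylbut-2-en-1-yl)-1-benzofuran-3-carboxylate | COc1cc(OCOC)ccc1-c1oc2cc(O)c(CC=C(C)C)c(O)c2c1C(=O)OC(C)(C)C | intermediate
17 | tert-butyl 4-hydroxy-6-methoxy-2-[2-methoxy-4-(methoxymethoxy)phenyl]-5-(3-methylbut-2-en-1-yl)-1-benzofuran-3-carboxylate | COc1cc(OCOC)ccc1-c1oc2cc(OC)c(CC=C(C)C)c(O)c2c1C(=O)OC(C)(C)C | intermediate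
18 | 3-(hydroxymethyl)-6-methoxy-2-[2-methoxy-4-(methoxymethoxy)phenyl]-5-(3-methylbut-2-en-1-yl)-1-benzofuran-4-ol | COc1cc(OCOC)ccc1-c1oc2cc(OC)c(CC=C(C)C)c(O)c2c1CO | intermediate
19 | 4-hydroxy-6-methoxy-2-[2-methoxy-4-(methoxymethoxy)phenyl]-5-(3-methylbut-2-en-1-yl)-1-benzofuran-3-carbaldehyde | COc1cc(OCOC)ccc1-c1oc2cc(OC)c(CC=C(C)C)c(O)c2c1C=O | intermediate
20 | 4-hydroxy-2-(4-hydroxy-2-methoxyphenyl)-6-methoxy-5-(3-methylbut-2-en-1-yl)-1-benzofuran-3-carbaldehyde | COc1cc(O)ccc1-c1oc2cc(OC)c(CC=C(C)C)c(O)c2c1C=O | target

## Step count and risk

Total step count: 13 steps. Longest linear sequence: 13 steps, from 1 to 20. Compounds 5 and 12 enter as bought side components in steps 4 and 8.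

**Step 9 (key step).** The closure may be slow, because the base rests mainly on the furylacetate position, where the ester acceptor is switched off as its enolate. During a long reaction time, hydrolysis by adventitious hydroxide, intermolecular condensation or air oxidation of the electron-rich phenoxide could take over. The fallback closes the same ring from its other Claisen bond (C4–C5), where the acceptor is a ring-bound ester that cannot be deprotonated, so an irreversible closure with a stoichiometric amide base is possible. It sets out from 7 and returns at 16. One equivalent of LiOH at 0 °C should cleave only the unhindered, non-conjugated acetate ester of 7 to {4-(tert-butoxycarbonyl)-3-(methoxycarbonyl)-5-[2-methoxy-4-(methoxymethoxy)phenyl]furan-2-yl}acetic acid F1. EtSH with EDC·HCl and DMAP gives the thioester 3-tert-butyl 4-methyl 5-[2-(ethylsulfanyl)-2-oxoethyl]-2-[2-methoxy-4-(methoxymethoxy)phenyl]furan-3,4-dicarboxylate F2. Fukuyama coupling with 13 and PdCl2(PPh3)2 gives the isomeric keto diester 3-tert-butyl 4-methyl 2-[2-methoxy-4-(methoxymethoxy)phenyl]-5-(6-methyl-2-oxohept-5-en-1-yl)furan-3,4-dicarboxylate F3. With LiN(i-Pr)2 (2.5 equiv, THF, −78 → 0 °C) F3 forms the ketone α,α'-dianion, whose terminal carbon attacks the ring methyl ester and gives 15 and then 16.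

**Step 4.** Bromine transfer between the two stabilised carbanions (halophilic attack) could scramble the partners and lead to homo-coupling, and substitution at the hindered carbon may be slow. If the cyclodehydration needed stronger acid, the tert-butyl ester or the acetal could be lost. The fallback builds the furan without a halogenated aroylacetate and attaches the aryl ring afterwards; it sets out from 5 and returns at 7. An interrupted Feist–Benary reaction of 5 with commercial tert-butyl 3-bromo-2-oxopropanoate (pyridine, THF) gives 3-tert-butyl 4-methyl 3-hydroxy-5-(2-methoxy-2-oxoethyl)-2,3-dihydrofuran-3,4-dicarboxylate F4 (racemic). Dehydration with MsCl and Et3N gives 3-tert-butyl 4-methyl 5-(2-methoxy-2-oxoethyl)furan-3,4-dicarboxylate F5, whose only ring C–H is at C2. Direct arylation (Pd(OAc)2, PCy3·HBF4, PivOH, K2CO3, DMA, 100 °C) with 1-bromo-2-methoxy-4-(methoxymethoxy)benzene F6, made from commercial 4-bromo-3-methoxyphenol with MOMCl and i-Pr2NEt, gives 7.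

**Step 10.** The discrimination between the two phenols may be incomplete, with over-methylation at O4 or C-methylation at C7. The fallback moves the methylation to the aldehyde stage, where the 4-hydroxyl is locked by a stronger hydrogen bond to the formyl oxygen; it sets out from 16 and returns at 19. LiAlH4 reduces 16 to 3-(hydroxymethyl)-2-[2-methoxy-4-(methoxymethoxy)phenyl]-5-(3-methylbut-2-en-1-yl)-1-benzofuran-4,6-diol F7. MnO2 oxidises it to 4,6-dihydroxy-2-[2-methoxy-4-(methoxymethoxy)phenyl]-5-(3-methylbut-2-en-1-yl)-1-benzofuran-3-carbaldehyde F8. MeI with K2CO3 in acetone then methylates the unchelated 6-hydroxyl to give 19.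

**Step 13.** Acid could add the 4-hydroxyl to the protonated prenyl double bond (closure to a dimethylchroman) or hydrate the alkene before the acetal is gone. The fallback avoids Brønsted acid by exchanging the acetal for silyl ethers and releasing the phenols with fluoride; it sets out from 19 and returns at 20. TESOTf (3 equiv) with 2,2'-bipyridyl in CH2Cl2 at 0 °C converts the aryl acetal directly into a silyl ether and also silylates O4, giving 6-methoxy-2-[2-methoxy-4-(triethylsilyloxy)phenyl]-5-(3-methylbut-2-en-1-yl)-4-(triethylsilyloxy)-1-benzofuran-3-carbaldehyde F9. Tetrabutylammonium fluoride buffered with AcOH in THF at 0 °C then gives 20.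

## Further compounds

F1 | step 9 | {4-(tert-butoxycarbonyl)-3-(methoxycarbonyl)-5-[2-methoxy-4-(methoxymethoxy)phenyl]furan-2-yl}acetic acid | OC(=O)Cc1oc(-c2ccc(OCOC)cc2OC)c(C(=O)OC(C)(C)C)c1C(=O)OC
F2 | step 9 | 3-tert-butyl 4-methyl 5-[2-(ethylsulfanyl)-2-oxoethyl]-2-[2-methoxy-4-(methoxymethoxy)phenyl]furan-3,4-dicarboxylate | CCSC(=O)Cc1oc(-c2ccc(OCOC)cc2OC)c(C(=O)OC(C)(C)C)c1C(=O)OC
F3 | step 9 | 3-tert-butyl 4-methyl 2-[2-methoxy-4-(methoxymethoxy)phenyl]-5-(6-methyl-2-oxohept-5-en-1-yl)furan-3,4-dicarboxylate | COC(=O)c1c(CC(=O)CCC=C(C)C)oc(-c2ccc(OCOC)cc2OC)c1C(=O)OC(C)(C)C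
F4 | step 4 | 3-tert-butyl 4-methyl 3-hydroxy-5-(2-methoxy-2-oxoethyl)-2,3-dihydrofuran-3,4-dicarboxylate (racemic) | COC(=O)CC1=C(C(=O)OC)C(O)(C(=O)OC(C)(C)C)CO1
F5 | step 4 | 3-tert-butyl 4-methyl 5-(2-methoxy-2-oxoethyl)furan-3,4-dicarboxylate | COC(=O)Cc1occ(C(=O)OC(C)(C)C)c1C(=O)OC
F6 | step 4 | 1-bromo-2-methoxy-4-(methoxymethoxy)benzene | COCOc1ccc(Br)c(OC)c1
F7 | step 10 | 3-(hydroxymethyl)-2-[2-methoxy-4-(methoxymethoxy)phenyl]-5-(3-methylbut-2-en-1-yl)-1-benzofuran-4,6-diol | COc1cc(OCOC)ccc1-c1oc2cc(O)c(CC=C(C)C)c(O)c2c1CO
F8 | step 10 | 4,6-dihydroxy-2-[2-methoxy-4-(methoxymethoxy)phenyl]-5-(3-methylbut-2-en-1-yl)-1-benzofuran-3-carbaldehyde | COc1cc(OCOC)ccc1-c1oc2cc(O)c(CC=C(C)C)c(O)c2c1C=O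
F9 | step 13 | 6-methoxy-2-[2-methoxy-4-(triethylsilyloxy)phenyl]-5-(3-methylbut-2-en-1-yl)-4-(triethylsilyloxy)-1-benzofuran-3-carbaldehyde | CC[Si](CC)(CC)Oc1ccc(-c2oc3cc(OC)c(CC=C(C)C)c(O[Si](CC)(CC)CC)c3c2C=O)c(OC)c1
A1 | alternative 1 | 3-formyl-2-(4-hydroxy-2-methoxyphenyl)-6-methoxy-5-(3-methylbut-2-en-1-yl)-1-benzofuran-4-yl 2,2-dimethylpropanoate | COc1cc(O)ccc1-c1oc2cc(OC)c(CC=C(C)C)c(OC(=O)C(C)(C)C)c2c1C=O
A2 | alternative 1 | 2-ethynyl-3-formyl-6-methoxy-5-(3-methylbut-2-en-1-yl)-1-benzofuran-4-yl 2,2-dimethylpropanoate | C#Cc1oc2cc(OC)c(CC=C(C)C)c(OC(=O)C(C)(C)C)c2c1C=O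
A3 | alternative 1 | 1,1-dimethoxy-3-(trimethylsilyloxy)buta-1,3-diene | COC(OC)=CC(=C)O[Si](C)(C)C
A4 | alternative 2 | 9-methoxy-3,7-bis(methoxymethoxy)-8-(3-methylbut-2-en-1-yl)-6H-[1]benzofuro[3,2-c]chromen-6-one | O=C1Oc2cc(OCOC)ccc2-c2oc3cc(OC)c(CC=C(C)C)c(OCOC)c3c21
A5 | alternative 2 | 2-bromo-5-(methoxymethoxy)phenyl 6-methoxy-4-(methoxymethoxy)-5-(3-methylbut-2-en-1-yl)-1-benzofuran-3-carboxylate | COCOc1ccc(Br)c(OC(=O)c2coc3cc(OC)c(CC=C(C)C)c(OCOC)c23)c1
A6 | alternative 3 | methyl 4-hydroxy-6-methoxy-2-[2-methoxy-4-(triisopropylsilyloxy)phenyl]-5-(3-methylbut-2-en-1-yl)-1-benzofuran-3-carboxylate | COC(=O)c1c(-c2ccc(O[Si](C(C)C)(C(C)C)C(C)C)cc2OC)oc2cc(OC)c(CC=C(C)C)c(O)c12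
A7 | alternative 3 | methyl 5-(diazoacetyl)-2-[2-methoxy-4-(triisopropylsilyloxy)phenyl]furan-3-carboxylate | COC(=O)c1cc(C(=O)C=[N+]=[N-])oc1-c1ccc(O[Si](C(C)C)(C(C)C)C(C)C)cc1OC
A8 | alternative 3 | 1-methoxy-5-methylhex-4-en-1-yne | COC#CCC=C(C)C
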